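The cyclohexane ring A and its fused seven-membered lactone are built first and joined through the C7 oxygen to an achiral (2E,4E)-hepta-2,4,6-trienoic acid. The hydroxymethylcyclohexene ring B (C1'–C6') is then closed last, on the assembled ester, by a catalyst-controlled endo Diels–Alder reaction of the arm's terminal diene C1'=C2'–C3'=C4' with methyl vinyl ketone. The step exploits the C2'=C3' double bond lying between the arm-bearing C1' and the CH2OH-bearing C3', and the cis relation of C1' and C6'; it forms C1'–C6' and C4'–C5', both stereocentres and the alkene at once. The activating acetyl group is the latent isopropyl group.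

Key step: step 18

Remark (locants): ring A = cyclohexane C1–C6 (C1 carbinol carbon carrying C7H2O, C2 lactone α-carbon, C3 ring-fusion carbon, C4 isopropyl carbon); ring B = cyclohexene C1'–C6' (C1' carries the acrylate arm, C3' the CH2OH group, C6' the isopropyl group). In the target C1 is S, C2 R, C3 S, C4 R, C1' R, C6' S.

Assumption: face selection by the two chiral catalysts follows their accepted transition-state models (benzyl-shielded iminium ion in step 3; α-C–H···O-bound s-trans enone in step 18, taken to behave like an acrylate); should either catalyst select the other face, its enantiomer is used.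

Step 1
Reactants: 1 but-2-yne-1,4-diol
Product: 2 (2E)-2-(tributylstannyl)but-2-ene-1,4-diol
Conditions: Bu3SnH, PdCl2(PPh3)2 (2 mol %), THF, 0 °C to rt
Reagents that add atoms: tributyltin hydride, CCCC[SnH](CCCC)CCCC
Why: Pd-catalysed hydrostannation adds H and SnBu3 syn across the symmetrical alkyne, so the two CH2OH groups become cis and no regiochemical question arises.

Step 2
Reactants: 2 (2E)-2-(tributylstannyl)but-2-ene-1,4-diol; 3 bromoethene
Product: 4 (2Z)-2-ethenylbut-2-ene-1,4-diol
Conditions: 3 (1 M in THF), Pd(PPh3)4 (5 mol %), CuI (10 mol %), DMF, 50 °C, sealed vessel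
Reagents that add atoms: none
Why: Stille coupling replaces tin by vinyl with retention of alkene geometry, so the CH2OH group on the diene terminus is trans to the vinyl group (the outside position needed for the cycloaddition).

Step 3
Reactants: 4 (2Z)-2-ethenylbut-2-ene-1,4-diol; 5 (2E)-4-methylpent-2-enal
Product: 7 (3aR,7R,7aR)-4-(hydroxymethyl)-7-(propan-2-yl)-1,3,3a,6,7,7a-hexahydro-2-benzofuran-1-ol (lactol, both anomers), via hydroxy aldehyde 6 (not isolated)
Conditions: (5S)-5-benzyl-2,2,3-trimethylimidazolidin-4-one hydrochloride (20 mol %), MeOH/H2O 19:1, rt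
Reagents that add atoms: none
Why: Iminium-ion-catalysed Diels–Alder reaction that closes ring A, in which the (E)-enal fixes C3-CHO and C4-isopropyl trans, the endo rule places CHO cis to the outside CH2OH of the diene terminus (C2/C3 cis), the unsubstituted diene terminus bonds to the hindered isopropyl-bearing β-carbon, the benzyl group of the (5S)-catalyst leaves the Cα-Si face open, and the cis γ-hydroxy aldehyde 6 then closes to the lactol.

Step 4
Reactants: 7 lactol
Product: 8 the tert-butyldimethylsilyl ether of the CH2OH group (C7–O) of 7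
Conditions: TBSCl (1.05 equiv), imidazole, CH2Cl2, −20 to 0 °C
Reagents that add atoms: tert-butyldimethylsilyl chloride, CC(C)(C)[Si](C)(C)Cl
Why: Silyl ether formation is selective for the unhindered primary allylic alcohol over the hemiacetal hydroxyl, which differentiates the two CH2OH groups of the diene.

Step 5
Reactants: 8 silylated lactol
Product: 9 [(1R,5R,6R)-2-({[tert-butyl(dimethyl)silyl]oxy}methyl)-6-ethenyl-5-(propan-2-yl)cyclohex-2-en-1-yl]methanol
Conditions: Ph3PCH3Br, KN(SiMe3)2, THF, 0 °C to rt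
Reagents that add atoms: methylenetriphenylphosphorane (from Ph3PCH3Br and KN(SiMe3)2), C=P(c1ccccc1)(c1ccccc1)c1ccccc1
Why: Wittig methylenation of the lactol through its open hydroxy-aldehyde form gives the C3 vinyl group and frees the C2 hydroxymethyl group without creating a stereocentre.

Step 6
Reactants: 9 homoallylic alcohol
Product: 10 epoxy alcohol, 9 with the ring C1=C6 bond epoxidised on the face cis to the C2 CH2OH group
Conditions: VO(acac)2 (5 mol %), t-BuOOH (decane), CH2Cl2, 0 °C to rt
Reagents that add atoms: tert-butyl hydroperoxide, CC(C)(C)OO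
Why: Hydroxyl-directed vanadium-catalysed epoxidation delivers oxygen to the trisubstituted ring alkene from the face of the homoallylic C2-CH2OH group, which sets the C1–O bond cis to the C2 substituent and leaves the vinyl group untouched.

Step 7
Reactants: 10 epoxy alcohol
Product: 11 ring A diol with C1(OH)(CH2OTBS), C2-CH2OH, C3-ethenyl and C4-isopropyl (C1-OH, C2-CH2OH and C3-ethenyl on one face, C7 and isopropyl on the other)
Conditions: LiAlH4, THF, 0 °C to rt; aqueous NaOH work-up
Reagents that add atoms: none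
Why: SN2 hydride opening of the trisubstituted epoxide occurs at the secondary carbon C6, so the tertiary C1–OH keeps the configuration set in step 6.

Step 8
Reactants: 11 diol
Product: 12 hydroxy acid, 11 with the C2 CH2OH group oxidised to CO2H
Conditions: TEMPO (20 mol %), PhI(OAc)2 (2.5 equiv), MeCN/pH 7 buffer, rt
Reagents that add atoms: water, O
Why: Oxoammonium (TEMPO) oxidation takes the primary alcohol through the aldehyde hydrate to the acid, while the tertiary alcohol, silyl ether and vinyl group are inert.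

Step 9
Reactants: 12 hydroxy acid; 13 tert-butyl 2-(bromomethyl)prop-2-enoate
Product: 14 the 2-(tert-butoxycarbonyl)prop-2-en-1-yl ester of 12
Conditions: KHCO3, DMF, rt
Reagents that add atoms: none
Why: Carboxylate O-alkylation by the allylic bromide (SN2 and SN2' lead to the same ester) proceeds under base too weak to touch the β-hydroxy acid.

Step 10
Reactants: 14 diene ester
Product: 15 bicyclic lactone, ring A cis-fused at C2/C3 to the ring C2–C(=O)–O–CH2–C(CO2tBu)=CH–C3, with C1 bearing OH and CH2OTBS
Conditions: second-generation Hoveyda–Grubbs catalyst RuCl2(H2IMes)(=CH–C6H4-2-OiPr) (5 mol %), toluene (5 mM), 80 °C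
Reagents that add atoms: none
Why: Ring-closing metathesis between the C3 vinyl group and the acrylate methylene closes the seven-membered lactone, helped by the cis C2/C3 arrangement, and the ring enforces the alkene geometry (C3 cis to CH2O).

Step 11
Reactants: 15 silylated bicyclic lactone
Product: 16 lactone diol, 15 with free C7 hydroxyl (primary and tertiary OH)
Conditions: HF·pyridine, pyridine, THF, 0 °C to rt
Reagents that add atoms: none
Why: Buffered fluoride desilylation removes the primary silyl ether without touching lactone, tert-butyl ester or tertiary alcohol.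

Step 12
Reactants: 17 2-bromoprop-2-en-1-ol
Product: 18 [(2-bromoprop-2-en-1-yl)oxy](tert-butyl)dimethylsilane
Conditions: TBSCl, imidazole, DMF, rt
Reagents that add atoms: tert-butyldimethylsilyl chloride, CC(C)(C)[Si](C)(C)Cl
Why: Standard silyl ether formation protects the future C3' hydroxymethyl group.

Step 13
Reactants: 18 bromoallyl silyl ether; 19 prop-2-enal
Product: 20 (2E)-4-({[tert-butyl(dimethyl)silyl]oxy}methyl)penta-2,4-dienal
Conditions: Pd(OAc)2 (5 mol %), NaHCO3, Bu4NCl, DMF, 40 °C
Reagents that add atoms: none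
Why: Heck reaction, in which the alkenylpalladium adds to the terminal carbon of acrolein and syn β-hydride elimination gives the (E)-dienal.

Step 14
Reactants: 20 dienal; 21 ethyl 2-(diethoxyphosphoryl)prop-2-enoate; 22 (4-methoxyphenyl)methanol
Product: 24 ethyl (2E,4E)-6-({[tert-butyl(dimethyl)silyl]oxy}methyl)-2-{[(4-methoxybenzyl)oxy]methyl}hepta-2,4,6-trienoate, via phosphonate carbanion 23 (not isolated)
Conditions: NaH, 22, THF, 0 °C; 21, 0 °C; then 20, 0 °C to rt
Reagents that add atoms: none
Why: Tandem oxa-Michael addition and Horner–Wadsworth–Emmons olefination, in which the alkoxide adds to the vinylphosphonate and the α-substituted phosphonate carbanion olefinates the aldehyde with the usual preference for the (E)-trisubstituted enoate (chain trans to the ester).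

Step 15
Reactants: 24 ethyl trienoate
Product: 25 (2E,4E)-6-({[tert-butyl(dimethyl)silyl]oxy}methyl)-2-{[(4-methoxybenzyl)oxy]methyl}hepta-2,4,6-trienoic acid
Conditions: LiOH·H2O, THF/MeOH/H2O, rt; then cold 1 M HCl to pH 4
Reagents that add atoms: lithium hydroxide, [Li+].[OH-]
Why: Saponification of the ethyl ester leaves the silyl and 4-methoxybenzyl ethers and the triene intact.

Step 16
Reactants: 16 lactone diol; 25 trienoic acid
Product: 27 the C7–O ester of 16 with 25 (tertiary C1-OH free), via mixed anhydride 26 (not isolated)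
Conditions: 2,4,6-trichlorobenzoyl chloride, Et3N, THF, rt; then 16, DMAP, toluene, rt
Reagents that add atoms: none
Why: Yamaguchi esterification acylates the primary neopentyl-type C7 hydroxyl through the mixed anhydride and acylpyridinium ion, while the tertiary hydroxyl does not react.

Step 17
Reactants: 27 hydroxy ester
Product: 28 the C1–O triethylsilyl ether of 27
Conditions: TESOTf, 2,6-lutidine, CH2Cl2, −78 to 0 °C
Reagents that add atoms: triethylsilyl trifluoromethanesulfonate, CC[Si](CC)(CC)OS(=O)(=O)C(F)(F)F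
Why: Silyl triflate silylation caps the hindered tertiary alcohol so that it cannot bind or protonate the boron Lewis acid of step 18.

Step 18
Reactants: 28 trienoate of the bicyclic lactone; 29 but-3-en-2-one
Product: 30 cycloadduct, 28 in which the arm now ends in a (1'R,6'R)-6'-acetyl-3'-({[tert-butyl(dimethyl)silyl]oxy}methyl)cyclohex-2'-en-1'-yl ring (acetyl cis to the arm)
Conditions: (S)-1-(2-methylphenyl)-3,3-diphenyltetrahydro-1H,3H-pyrrolo[1,2-c][1,3,2]oxazaborole (20 mol %), Tf2NH (16 mol %), 29 (5 equiv), CH2Cl2, −78 to −40 °C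
Reagents that add atoms: none
Why: A concerted, asynchronous, Lewis-acid-catalysed (4+2) cycloaddition joins the terminal s-cis diene C1'=C2'–C3'=C4' of the arm to boron-bound methyl vinyl ketone; the closest known reaction type is the Diels–Alder reaction of 1- and 2-substituted butadienes with acyclic enones under a protonated chiral oxazaborolidine. Ring B is closed intermolecularly by the two new bonds C1'–C6' and C4'–C5' formed suprafacially on both partners, which is why the alkene appears at C2'=C3'. C1' and C6' are created together, their cis relation coming from the endo orientation of the coordinated acetyl group toward the (E)-configured C1' substituent and their absolute sense from the catalyst, which leaves the Cα-Si face of s-trans enone open; ring A is too remote to interfere, so the step is reagent-controlled. Regioselectivity (acetyl on C6', next to C1' and para to C3') is secured because the 1-alkenyl and 3-silyloxymethyl substituents both place the largest HOMO coefficient on C4', which bonds to the enone β-carbon. Site selectivity is secured because the other diene of the triene ends in the fully substituted ester-bearing carbon and cannot compete, and chemoselectivity because the excess enone binds boron far better than ester carbonyls once the tertiary alcohol is capped.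

Step 19
Reactants: 30 methyl ketone
Product: 31 the (1'R,6'R)-6'-(prop-1-en-2-yl) compound, 30 with C=O replaced by C=CH2
Conditions: Zn, CH2Br2, TiCl4, THF/CH2Cl2, 0 °C to rt
Reagents that add atoms: dibromomethane, BrCBr
Why: Non-basic zinc/titanium methylenation (Takai–Lombardo type) converts the methyl ketone into the isopropenyl group without enolisation, so the cis C6' stereocentre is retained and esters and lactone are not attacked.

Step 20
Reactants: 31 isopropenyl compound
Product: 32 fully protected target with (1'R,6'S)-6'-(propan-2-yl)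
Conditions: H2 (1 atm), RhCl(PPh3)3 (10 mol %), benzene/EtOH 1:1, rt
Reagents that add atoms: none
Why: Homogeneous hydrogenation reduces the 1,1-disubstituted exocyclic alkene much faster than the three trisubstituted alkenes (ring B alkene and the two enoates) and creates no stereocentre.

Step 21
Reactants: 32 protected target
Product: 33 CNP0361406.10 (target)
Conditions: CF3CO2H/CH2Cl2/H2O 10:10:1, anisole, 0 °C to rt; then aqueous NaHCO3/MeOH, rt, and acidification to pH 3
Reagents that add atoms: none
Why: Global acidolysis cleaves the tert-butyl ester (loss of isobutene), the 4-methoxybenzyl ether (benzylic cation trapped by anisole) and both silyl ethers in one operation, while lactone, ester, tertiary alcohol and alkenes should survive.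

Compound list
1 | but-2-yne-1,4-diol | OCC#CCO | starting material
2 | (2E)-2-(tributylstannyl)but-2-ene-1,4-diol | OC/C=C(/[Sn](CCCC)(CCCC)CCCC)CO | intermediate
3 | bromoethene | BrC=C | starting material
4 | (2Z)-2-ethenylbut-2-ene-1,4-diol | OC/C=C(/C=C)CO | intermediate
5 | (2E)-4-methylpent-2-enal | CC(C)/C=C/C=O | starting material
6 | (1R,2R,6R)-2,3-bis(hydroxymethyl)-6-(propan-2-yl)cyclohex-3-ene-1-carbaldehyde | CC(C)[C@H]1CC=C(CO)[C@H](CO)[C@@H]1C=O | intermediate
7 | (3aR,7R,7aR)-4-(hydroxymethyl)-7-(propan-2-yl)-1,3,3a,6,7,7a-hexahydro-2-benzofuran-1-ol (anomers) | CC(C)[C@H]1CC=C(CO)[C@@H]2COC(O)[C@H]12 | intermediate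
8 | tert-butyldimethylsilyl ether of the CH2OH group of 7 | CC(C)[C@H]1CC=C(CO[Si](C)(C)C(C)(C)C)[C@@H]2COC(O)[C@H]12 | intermediate
9 | [(1R,5R,6R)-2-({[tert-butyl(dimethyl)silyl]oxy}methyl)-6-ethenyl-5-(propan-2-yl)cyclohex-2-en-1-yl]methanol | CC(C)[C@H]1CC=C(CO[Si](C)(C)C(C)(C)C)[C@H](CO)[C@@H]1C=C | intermediate
10 | 9 with the ring alkene epoxidised on the face cis to the CH2OH group | CC(C)[C@H]1C[C@@H]2O[C@]2(CO[Si](C)(C)C(C)(C)C)[C@H](CO)[C@@H]1C=C | intermediate
11 | ring A diol: C1(OH)(CH2OTBS), C2-CH2OH, C3-ethenyl, C4-isopropyl; OH, CH2OH and ethenyl cis, isopropyl trans | CC(C)[C@H]1CC[C@@](O)(CO[Si](C)(C)C(C)(C)C)[C@H](CO)[C@@H]1C=C | intermediate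
12 | hydroxy acid: 11 with C2-CH2OH oxidised to CO2H | CC(C)[C@H]1CC[C@@](O)(CO[Si](C)(C)C(C)(C)C)[C@H](C(=O)O)[C@@H]1C=C | intermediate
13 | tert-butyl 2-(bromomethyl)prop-2-enoate | C=C(CBr)C(=O)OC(C)(C)C | starting material
14 | 2-(tert-butoxycarbonyl)prop-2-en-1-yl ester of 12 | CC(C)[C@H]1CC[C@@](O)(CO[Si](C)(C)C(C)(C)C)[C@H](C(=O)OCC(=C)C(=O)OC(C)(C)C)[C@@H]1C=C | intermediate
15 | bicyclic lactone (ring A cis-fused to the seven-membered unsaturated lactone carrying CO2tBu; C1 with OH and CH2OTBS) | CC(C)[C@H]1CC[C@@](O)(CO[Si](C)(C)C(C)(C)C)[C@@H]2C(=O)OCC(C(=O)OC(C)(C)C)=C[C@H]12 | intermediate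
16 | lactone diol: 15 with free C7-OH | CC(C)[C@H]1CC[C@@](O)(CO)[C@@H]2C(=O)OCC(C(=O)OC(C)(C)C)=C[C@H]12 | intermediate
17 | 2-bromoprop-2-en-1-ol | OCC(Br)=C | starting material
18 | [(2-bromoprop-2-en-1-yl)oxy](tert-butyl)dimethylsilane | C=C(Br)CO[Si](C)(C)C(C)(C)C | intermediate
19 | prop-2-enal | C=CC=O | starting material
20 | (2E)-4-({[tert-butyl(dimethyl)silyl]oxy}methyl)penta-2,4-dienal | C=C(CO[Si](C)(C)C(C)(C)C)/C=C/C=O | intermediate
21 | ethyl 2-(diethoxyphosphoryl)prop-2-enoate | C=C(C(=O)OCC)P(=O)(OCC)OCC | starting material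
22 | (4-methoxyphenyl)methanol | COc1ccc(CO)cc1 | starting material
23 | sodium salt of the carbanion of ethyl 2-(diethoxyphosphoryl)-3-[(4-methoxybenzyl)oxy]propanoate | CCOC(=O)[C-](COCc1ccc(OC)cc1)P(=O)(OCC)OCC.[Na+] | intermediate
24 | ethyl (2E,4E)-6-({[tert-butyl(dimethyl)silyl]oxy}methyl)-2-{[(4-methoxybenzyl)oxy]methyl}hepta-2,4,6-trienoate | CCOC(=O)/C(COCc1ccc(OC)cc1)=C/C=C/C(=C)CO[Si](C)(C)C(C)(C)C | intermediate
25 | (2E,4E)-6-({[tert-butyl(dimethyl)silyl]oxy}methyl)-2-{[(4-methoxybenzyl)oxy]methyl}hepta-2,4,6-trienoic acid | OC(=O)/C(COCc1ccc(OC)cc1)=C/C=C/C(=C)CO[Si](C)(C)C(C)(C)C | intermediate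
26 | mixed anhydride of 25 with 2,4,6-trichlorobenzoic acid | O=C(OC(=O)/C(COCc1ccc(OC)cc1)=C/C=C/C(=C)CO[Si](C)(C)C(C)(C)C)c1c(Cl)cc(Cl)cc1Cl | intermediate
27 | C7–O ester of 16 with 25 (C1-OH free) | CC(C)[C@H]1CC[C@@](O)(COC(=O)/C(COCc3ccc(OC)cc3)=C/C=C/C(=C)CO[Si](C)(C)C(C)(C)C)[C@@H]2C(=O)OCC(C(=O)OC(C)(C)C)=C[C@H]12 | intermediate
28 | C1–O triethylsilyl ether of 27 | CC(C)[C@H]1CC[C@@](O[Si](CC)(CC)CC)(COC(=O)/C(COCc3ccc(OC)cc3)=C/C=C/C(=C)CO[Si](C)(C)C(C)(C)C)[C@@H]2C(=O)OCC(C(=O)OC(C)(C)C)=C[C@H]12 | intermediate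
29 | but-3-en-2-one | CC(=O)C=C | starting material
30 | cycloadduct with ring B as (1'R,6'R)-6'-acetyl-3'-(silyloxymethyl)cyclohex-2'-en-1'-yl, acetyl cis to the arm | CC(C)[C@H]1CC[C@@](O[Si](CC)(CC)CC)(COC(=O)/C(COCc3ccc(OC)cc3)=C/[C@H]4C=C(CO[Si](C)(C)C(C)(C)C)CC[C@H]4C(C)=O)[C@@H]2C(=O)OCC(C(=O)OC(C)(C)C)=C[C@H]12 | intermediate
31 | 30 with acetyl converted to prop-1-en-2-yl (1'R,6'R) | CC(C)[C@H]1CC[C@@](O[Si](CC)(CC)CC)(COC(=O)/C(COCc3ccc(OC)cc3)=C/[C@H]4C=C(CO[Si](C)(C)C(C)(C)C)CC[C@H]4C(C)=C)[C@@H]2C(=O)OCC(C(=O)OC(C)(C)C)=C[C@H]12 | intermediate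
32 | fully protected target, isopropyl at C6' (1'R,6'S) | CC(C)[C@H]1CC[C@@](O[Si](CC)(CC)CC)(COC(=O)/C(COCc3ccc(OC)cc3)=C/[C@H]4C=C(CO[Si](C)(C)C(C)(C)C)CC[C@H]4C(C)C)[C@@H]2C(=O)OCC(C(=O)OC(C)(C)C)=C[C@H]12 | intermediate
33 | CNP0361406.10 | CC(C)[C@H]1CC[C@@](O)(COC(=O)/C(=C/[C@H]2C=C(CO)CC[C@H]2C(C)C)CO)[C@@H]2C(=O)OCC(C(=O)O)=C[C@H]12 | target

Total step count: 21. Longest linear sequence: 17 steps (steps 1–11, then 16–21, from 1 to 33).

Steps most likely to fail

Step 18. The many carbonyl and ether oxygens of 28 may compete with the enone for the boron Lewis acid, so that activation and face discrimination fall off and the triene is consumed unselectively. The fallback moves the cycloaddition before the fragment union; it sets out from 24 (with 29 and 16) and comes back at 33. Ethyl trienoate 24 and 29 under the same type of catalysis should give ethyl (2E)-3-[(1R,6R)-6-acetyl-3-({[tert-butyl(dimethyl)silyl]oxy}methyl)cyclohex-2-en-1-yl]-2-{[(4-methoxybenzyl)oxy]methyl}prop-2-enoate F1. Methylenation as in step 19 gives the isopropenyl ester F2, hydrogenation as in step 20 the isopropyl ester F3, and LiOH the acid F4. Esterification of F4 with diol 16 (EDC·HCl, DMAP, CH2Cl2) gives the protected ester F5 with its tertiary alcohol free, and acidolysis as in step 21 gives 33.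

Step 3. The β-branched iminium ion may add too slowly to the trisubstituted diene terminus, so that an uncatalysed background reaction erodes regio-, endo and facial selectivity. The fallback is an auxiliary-controlled, Lewis-acid-promoted Diels–Alder reaction; it sets out from 4 and comes back at 7. Diol 4 is silylated (TESCl, imidazole) to (2Z)-1,4-bis[(triethylsilyl)oxy]-2-ethenylbut-2-ene F6. (2E)-4-Methylpent-2-enoic acid is converted (pivaloyl chloride, Et3N; then lithiated (4S)-4-benzyl-1,3-oxazolidin-2-one) into the imide (4S)-4-benzyl-3-[(2E)-4-methylpent-2-enoyl]-1,3-oxazolidin-2-one F7. F6 and F7 with Et2AlCl in CH2Cl2 at −78 °C should give the endo imide cycloadduct F8 (chelated s-cis imide, diene anti to the benzyl group, again the Cα-Si face). LiBH4 removes the auxiliary to give the primary alcohol F9, DMP oxidation gives the aldehyde F10, and AcOH/THF/H2O removes both silyl groups, whereupon hydroxy aldehyde 6 closes to lactol 7.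

Step 14. The alkoxide may be lost again from the phosphonate carbanion (retro-Michael) and add to the dienal instead, and the olefination may not be fully (E)-selective. The fallback is a Morita–Baylis–Hillman route; it sets out from 20 and comes back at 24. Dienal 20 and ethyl acrylate with DABCO give ethyl (4E)-3-hydroxy-2-methylidene-6-({[tert-butyl(dimethyl)silyl]oxy}methyl)hepta-4,6-dienoate F11. NBS/Me2S in CH2Cl2 brominates with allylic transposition to the thermodynamically preferred ethyl (2Z,4E)-2-(bromomethyl)-6-({[tert-butyl(dimethyl)silyl]oxy}methyl)hepta-2,4,6-trienoate F12 (chain trans to the ester). Ag2O and alcohol 22 then displace the primary allylic bromide to give 24.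

Further compounds
F1 | step 18 | ethyl (2E)-3-[(1R,6R)-6-acetyl-3-({[tert-butyl(dimethyl)silyl]oxy}methyl)cyclohex-2-en-1-yl]-2-{[(4-methoxybenzyl)oxy]methyl}prop-2-enoate | CCOC(=O)/C(COCc1ccc(OC)cc1)=C/[C@H]2C=C(CO[Si](C)(C)C(C)(C)C)CC[C@H]2C(C)=O
F2 | step 18 | ethyl (2E)-3-[(1R,6R)-3-({[tert-butyl(dimethyl)silyl]oxy}methyl)-6-(prop-1-en-2-yl)cyclohex-2-en-1-yl]-2-{[(4-methoxybenzyl)oxy]methyl}prop-2-enoate | CCOC(=O)/C(COCc1ccc(OC)cc1)=C/[C@H]2C=C(CO[Si](C)(C)C(C)(C)C)CC[C@H]2C(C)=C
F3 | step 18 | ethyl (2E)-3-[(1R,6S)-3-({[tert-butyl(dimethyl)silyl]oxy}methyl)-6-(propan-2-yl)cyclohex-2-en-1-yl]-2-{[(4-methoxybenzyl)oxy]methyl}prop-2-enoate | CCOC(=O)/C(COCc1ccc(OC)cc1)=C/[C@H]2C=C(CO[Si](C)(C)C(C)(C)C)CC[C@H]2C(C)C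
F4 | step 18 | (2E)-3-[(1R,6S)-3-({[tert-butyl(dimethyl)silyl]oxy}methyl)-6-(propan-2-yl)cyclohex-2-en-1-yl]-2-{[(4-methoxybenzyl)oxy]methyl}prop-2-enoic acid | OC(=O)/C(COCc1ccc(OC)cc1)=C/[C@H]2C=C(CO[Si](C)(C)C(C)(C)C)CC[C@H]2C(C)C
F5 | step 18 | C7–O ester of 16 with F4 (32 without the triethylsilyl group) | CC(C)[C@H]1CC[C@@](O)(COC(=O)/C(COCc3ccc(OC)cc3)=C/[C@H]4C=C(CO[Si](C)(C)C(C)(C)C)CC[C@H]4C(C)C)[C@@H]2C(=O)OCC(C(=O)OC(C)(C)C)=C[C@H]12
F6 | step 3 | (2Z)-1,4-bis[(triethylsilyl)oxy]-2-ethenylbut-2-ene | CC[Si](CC)(CC)OC/C=C(/C=C)CO[Si](CC)(CC)CC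
F7 | step 3 | (4S)-4-benzyl-3-[(2E)-4-methylpent-2-enoyl]-1,3-oxazolidin-2-one | CC(C)/C=C/C(=O)N1[C@@H](Cc2ccccc2)COC1=O
F8 | step 3 | imide cycloadduct (ring A with C2-CH2OTES cis to the C3 acyl group, isopropyl trans) | CC(C)[C@H]1CC=C(CO[Si](CC)(CC)CC)[C@H](CO[Si](CC)(CC)CC)[C@@H]1C(=O)N1[C@@H](Cc2ccccc2)COC1=O
F9 | step 3 | primary alcohol from reductive removal of the auxiliary | CC(C)[C@H]1CC=C(CO[Si](CC)(CC)CC)[C@H](CO[Si](CC)(CC)CC)[C@@H]1CO
F10 | step 3 | bis(triethylsilyl) ether of aldehyde 6 | CC(C)[C@H]1CC=C(CO[Si](CC)(CC)CC)[C@H](CO[Si](CC)(CC)CC)[C@@H]1C=O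
F11 | step 14 | ethyl (4E)-3-hydroxy-2-methylidene-6-({[tert-butyl(dimethyl)silyl]oxy}methyl)hepta-4,6-dienoate (racemic) | C=C(C(=O)OCC)C(O)/C=C/C(=C)CO[Si](C)(C)C(C)(C)C
F12 | step 14 | ethyl (2Z,4E)-2-(bromomethyl)-6-({[tert-butyl(dimethyl)silyl]oxy}methyl)hepta-2,4,6-trienoate | CCOC(=O)/C(CBr)=C/C=C/C(=C)CO[Si](C)(C)C(C)(C)C
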